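Its constants are invented; what happens was integrated by code.

Per cent of the substrate charged was the unit I counted single product in, across flasks that differed in their charge of coupling partner.

    substrate + coupling partner → single product + by-product (k1 = 9.3 L mol⁻¹ s⁻¹)
    substrate + coupling partner → other mono adduct + by-product (k2 = 9.3 L mol⁻¹ s⁻¹)
    coupling partner + single product → double product + by-product (k3 = 17 L mol⁻¹ s⁻¹)
    coupling partner + other mono adduct → double product + by-product (k4 = 29 L mol⁻¹ s⁻¹)
    coupling partner ⇌ dormant form (K5 = 0.30, k5 = 0.061 s⁻¹)
    coupling partner → decomposition product (k6 = 1.8 × 10⁻⁵ s⁻¹)

all flasks: substrate 0.050 M; time 40 s

| flask | coupling partner |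
|---|---|
| birch | 0.0150 M |
| oak | 0.0400 M |
| alder | 0.120 M |
| ash | 0.400 M |

- "hardly changes" means that all values lie within two and a half points (for a concentration: within two and a half percent of the largest)
- run time (birch): 40 s

* amount of single product at the end, in percent of the substrate charged for birch, oak, alder, ash, in this order
* how the row runs (hardly changes / falls, then rises / rises all the way / rises, then falls / falls all the way)

At any one moment single product gained at 9.3 L mol⁻¹ s⁻¹ × [substrate][coupling partner] and lost at 17 L mol⁻¹ s⁻¹ × [single product][coupling partner]. The [coupling partner] cancelled, so the comparison came down to the crest ratio, the value of [single product]/[substrate] at which gain and loss balance: 0.547, a selectivity factor. Below it single product grew; above it single product shrank.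

The ratio drifted upward as a flask ran, so I asked how far each charge could carry it. I reckoned by hand on exposure, the time integral of [coupling partner]. The crest ratio came at an exposure of 0.0562 M·s, with 35.1% of the substrate left and 19.2% as single product. Counting one coupling partner per mono adduct and two per double product, that crest cost 0.0483 M. Oak's charge fell short of this. Alder's charge stood above it, so I expected a rise to oak and a fall by alder.

The forecast, holding for birch and oak that “the partner is limiting”, gave 11.2%, 18.8%, 0.001% and 0%, with the shape "rises, then falls". The simulation gave 11.2%, 18.8%, 0% and 0%, with the shape "rises, then falls".

In oak the ratio stood at 0.433 after 40.0 s, below 0.547, with coupling partner, the limiting reagent there, at 0% of its charge: oak stopped on the rising side. In alder the ratio had reached 5.90 by 20.0 s, above the crest ratio, on the falling side. In ash the loss of single product is the third step's work: with that step taken away, ash held 50.0% single product instead of 0%.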